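**Retrosynthetic overview**
- The C5 acetate is installed last by SN2 inversion (Mitsunobu, AcOH) of the C5-epimeric alcohol of the finished bicycle.
- The tetrahydrofuran (second ring) is closed by 5-exo opening of a trans C5–C6 oxirane by the tertiary C12–OH, with inversion at C6.
- The C7–C8 bond comes from an anti/Felkin aldol between the dianion of (R)-2-chloro-4-hydroxy-4-octenylcyclopentenone and a trans-epoxy aldehyde made by amine-catalysed epoxidation of an achiral enal.
- The chlorohydroxycyclopentenone comes from (R)-4-allyl-4-hydroxycyclopentenone by Z-selective cross-metathesis and epoxidation/HCl.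
- The allyl carbinol comes from achiral cyclopent-4-ene-1,3-dione by chiral-diol-catalysed enantioselective allylboration, which sets C12. Ring order: the carbocycle is present from the start, the oxacycle is formed in step 8.

Assumptions: allyldiisopropoxyborane is taken as purchasable (otherwise one operation from allylmagnesium bromide and triisopropyl borate); the diol enantiomer in step 1 is chosen to deliver the (R)-carbinol. This is a paper proposal; no step has been run.
Locants: prostanoid-type C1–C20 (C1 = ester carbon; C5, C6, C7 = oxygenated chain carbons; C8–C12 = ring, with C9 = C=O, C10 = C–Cl, C12 = quaternary C–O; C13–C20 = octenyl chain).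

**Step 1**
Reactants: 1 cyclopent-4-ene-1,3-dione; 2 allyldiisopropoxyborane
Product: 4 (4R)-4-hydroxy-4-(prop-2-en-1-yl)cyclopent-2-en-1-one, via diisopropyl (1R)-4-oxo-1-(prop-2-en-1-yl)cyclopent-2-en-1-yl borate 3 (not isolated)
Conditions: the appropriate enantiomer of 3,3′-Br2-BINOL (15 mol %), 2 (1.05 equiv), PhMe/PhCF3 3:1, −35 °C; 1 M HCl work-up
Reagents that add atoms: none
Why: Proposed new method: the diol exchanges one isopropoxide of 2 to give a more Lewis-acidic chiral allylboronate held rigid by an internal O–H···O hydrogen bond, the doubly activated carbonyl of 1 binds boron, and allyl is delivered through a closed chair transition state with the flat vinyl arm equatorial and the CH2 arm axial, so one enantiotopic C=O face is attacked and C12 is set as R, while the less electrophilic enone carbonyl of the product and the acidic CH2 (no base present) are left alone; the closest known reaction is the 3,3′-dibromo-BINOL-catalysed (Schaus-type) allylboration of aryl methyl ketones and acyclic enones, not yet shown on a cyclic ene-1,3-dione.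

**Step 2**
Reactants: 4 (4R)-4-hydroxy-4-(prop-2-en-1-yl)cyclopent-2-en-1-one; 5 hept-1-ene
Product: 6 (4R)-4-hydroxy-4-[(2Z)-oct-2-en-1-yl]cyclopent-2-en-1-one
Conditions: Grubbs Z-selective Ru catalyst (cyclometalated N-adamantyl NHC, nitrato; 3 mol %), 5 (6 equiv), THF, 35 °C, Ar stream
Reagents that add atoms: none
Why: Z-selective olefin cross-metathesis, in which the chelated catalyst forces an all-syn ruthenacyclobutane and so gives the cis C14=C15 alkene; the electron-poor ring C=C and the free tertiary alcohol do not take part and C12 is untouched.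

**Step 3**
Reactants: 6 (4R)-4-hydroxy-4-[(2Z)-oct-2-en-1-yl]cyclopent-2-en-1-one
Product: 9 (4R)-2-chloro-4-hydroxy-4-[(2Z)-oct-2-en-1-yl]cyclopent-2-en-1-one, via (2R,3S,4R)-2,3-epoxy-4-hydroxy-4-[(2Z)-oct-2-en-1-yl]cyclopentan-1-one 7 (not isolated), via (2S,3R,4R)-2-chloro-3,4-dihydroxy-4-[(2Z)-oct-2-en-1-yl]cyclopentan-1-one 8 (not isolated)
Conditions: 30% H2O2, K2CO3 (0.3 equiv), MeOH, 0 °C; Na2SO3, extract; crude 7, conc. HCl (3 equiv), THF, 0 °C → rt
Reagents that add atoms: hydrogen peroxide, OO (oxirane O of 7 and 3-OH of 8, lost again as water); hydrogen chloride, Cl (the chlorine of 9)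
Why: Weitz–Scheffer nucleophilic epoxidation touches only the enone (oxirane drawn cis to OH; either epoxide diastereomer converges), chloride then opens the epoxy ketone at the α-carbon and the β-hydroxy ketone dehydrates to the α-chloroenone (the known epoxy ketone → 2-chloroenone sequence), with carbonate at 0 °C chosen to keep racemising retro-aldol opening at C12 negligible.

**Step 4**
Reactants: 10 methyl hex-5-enoate; 11 (2E)-but-2-enal
Product: 12 methyl (5E)-7-oxohept-5-enoate
Conditions: Hoveyda–Grubbs II (2 mol %), 11 (4 equiv), CH2Cl2, 40 °C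
Reagents that add atoms: none
Why: Cross-metathesis of a terminal olefin with an enal partner gives the E-enal under thermodynamic control; the methyl ester is inert.

**Step 5**
Reactants: 12 methyl (5E)-7-oxohept-5-enoate
Product: 13 methyl 4-[(2S,3R)-3-formyloxiran-2-yl]butanoate (5S,6R; trans)
Conditions: (R)-2-{bis[3,5-bis(trifluoromethyl)phenyl](trimethylsilyloxy)methyl}pyrrolidine (10 mol %), 35% H2O2 (1.3 equiv), CH2Cl2, rt; used at once
Reagents that add atoms: hydrogen peroxide, OO
Why: Jørgensen iminium–enamine epoxidation, in which hydroperoxide adds to the β-carbon of the E-iminium ion on the face left open by the diarylsilyloxymethyl group and the enamine closes the oxirane, giving the trans (2R,3S)-epoxy aldehyde expected from the (R)-catalyst in high ee.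

**Step 6**
Reactants: 9 (4R)-2-chloro-4-hydroxy-4-[(2Z)-oct-2-en-1-yl]cyclopent-2-en-1-one; 13 methyl 4-[(2S,3R)-3-formyloxiran-2-yl]butanoate
Product: 16 methyl 4-[(2S,3S)-3-{(S)-[(1S,5R)-3-chloro-5-hydroxy-5-[(2Z)-oct-2-en-1-yl]-2-oxocyclopent-3-en-1-yl](hydroxy)methyl}oxiran-2-yl]butanoate (5S,6S,7S,8S,12R), via dilithium (3R)-5-chloro-3-[(2Z)-oct-2-en-1-yl]cyclopenta-1,4-diene-1,3-bis(olate) 14 (not isolated), via the dilithium O7,O12-aldolate of the adduct 15 (not isolated)
Conditions: LDA (2.2 equiv), THF, −78 °C, 30 min; 13 (1.2 equiv), −78 °C, 15 min; AcOH quench at −78 °C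
Reagents that add atoms: none
Why: Directed lithium-enolate aldol addition, in which the ring enolate reacts through a Zimmerman–Traxler chair (anti aldol, C7 S with C8 S), the aldehyde is delivered on the face of the C12 lithium alkoxide away from the octenyl chain (C8 substituent cis to O12), and Felkin–Anh/Cornforth attack anti to the oxirane C–O bond of 13 is the matched facial sense.

**Step 7**
Reactants: 16 (5S,6S,7S,8S,12R) epoxy diol
Product: 17 methyl 4-[(2S,3R)-3-{(S)-acetoxy[(1S,5R)-3-chloro-5-hydroxy-5-[(2Z)-oct-2-en-1-yl]-2-oxocyclopent-3-en-1-yl]methyl}oxiran-2-yl]butanoate (5S,6R,7S,8S,12R)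
Conditions: Ac2O (1.5 equiv), pyridine, CH2Cl2, 0 °C → rt (no DMAP)
Reagents that add atoms: acetic anhydride, CC(=O)OC(C)=O
Why: Acylation of the only secondary alcohol; the tertiary C12–OH and the oxirane do not react with Ac2O/pyridine, and leaving out DMAP limits β-elimination of the new C7 acetate.

**Step 8**
Reactants: 17 (5S,6R,7S,8S,12R) epoxy acetate
Product: 18 methyl (5S)-5-[(2S,3S,3aS,6aR)-3-acetoxy-5-chloro-6a-[(2Z)-oct-2-en-1-yl]-4-oxo-3,3a,4,6a-tetrahydro-2H-cyclopenta[b]furan-2-yl]-5-hydroxypentanoate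
Conditions: CSA (10 mol %), CH2Cl2, 0 °C
Reagents that add atoms: none
Why: Acid-catalysed 5-exo-tet epoxide opening (intramolecular etherification), in which the tertiary C12–OH, held cis to the side chain, attacks C6 with inversion to close the cis-fused tetrahydrofuran (C6 becomes S) and leaves the C5 oxygen as a free alcohol with its configuration (S) retained.

**Step 9**
Reactants: 18 (5S) bicyclic alcohol
Product: 19 methyl (5R)-5-acetoxy-5-[(2S,3S,3aS,6aR)-3-acetoxy-5-chloro-6a-[(2Z)-oct-2-en-1-yl]-4-oxo-3,3a,4,6a-tetrahydro-2H-cyclopenta[b]furan-2-yl]pentanoate (CNP0318775.1)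
Conditions: PPh3, DIAD, AcOH (2 equiv each), toluene, 0 °C → rt
Reagents that add atoms: acetic acid, CC(=O)O
Why: Mitsunobu esterification, in which acetate displaces the alkoxyphosphonium by SN2, inverting C5 (S → R) and installing the second acetate under near-neutral conditions tolerated by the β-acetoxy ketone and the chloroenone.

**Compound list**
1 | cyclopent-4-ene-1,3-dione | O=C1CC(=O)C=C1 | starting material
2 | allyldiisopropoxyborane (diisopropyl prop-2-en-1-ylboronate) | C=CCB(OC(C)C)OC(C)C | starting material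
3 | diisopropyl (1R)-4-oxo-1-(prop-2-en-1-yl)cyclopent-2-en-1-yl borate | C=CC[C@]1(OB(OC(C)C)OC(C)C)C=CC(=O)C1 | intermediate (not isolated)
4 | (4R)-4-hydroxy-4-(prop-2-en-1-yl)cyclopent-2-en-1-one | C=CC[C@]1(O)C=CC(=O)C1 | intermediate
5 | hept-1-ene | C=CCCCCC | starting material
6 | (4R)-4-hydroxy-4-[(2Z)-oct-2-en-1-yl]cyclopent-2-en-1-one | CCCCC/C=C\C[C@]1(O)C=CC(=O)C1 | intermediate
7 | (2R,3S,4R)-2,3-epoxy-4-hydroxy-4-[(2Z)-oct-2-en-1-yl]cyclopentan-1-one (oxirane cis to OH) | CCCCC/C=C\C[C@]1(O)[C@H]2O[C@H]2C(=O)C1 | intermediate (not isolated)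
8 | (2S,3R,4R)-2-chloro-3,4-dihydroxy-4-[(2Z)-oct-2-en-1-yl]cyclopentan-1-one | CCCCC/C=C\C[C@]1(O)[C@@H](O)[C@H](Cl)C(=O)C1 | intermediate (not isolated)
9 | (4R)-2-chloro-4-hydroxy-4-[(2Z)-oct-2-en-1-yl]cyclopent-2-en-1-one | CCCCC/C=C\C[C@]1(O)C=C(Cl)C(=O)C1 | intermediate
10 | methyl hex-5-enoate | COC(=O)CCCC=C | starting material
11 | (2E)-but-2-enal | C/C=C/C=O | starting material
12 | methyl (5E)-7-oxohept-5-enoate | COC(=O)CCC/C=C/C=O | intermediate
13 | methyl 4-[(2S,3R)-3-formyloxiran-2-yl]butanoate | COC(=O)CCC[C@@H]1O[C@H]1C=O | intermediate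
14 | dilithium (3R)-5-chloro-3-[(2Z)-oct-2-en-1-yl]cyclopenta-1,4-diene-1,3-bis(olate) | CCCCC/C=C\C[C@]1([O-])C=C(Cl)C([O-])=C1.[Li+].[Li+] | intermediate (not isolated)
15 | dilithium O7,O12-aldolate of 16 (5S,6S,7S,8S,12R) | CCCCC/C=C\C[C@]1([O-])C=C(Cl)C(=O)[C@H]1[C@H]([O-])[C@@H]2O[C@H]2CCCC(=O)OC.[Li+].[Li+] | intermediate (not isolated)
16 | methyl 4-[(2S,3S)-3-{(S)-[(1S,5R)-3-chloro-5-hydroxy-5-[(2Z)-oct-2-en-1-yl]-2-oxocyclopent-3-en-1-yl](hydroxy)methyl}oxiran-2-yl]butanoate | CCCCC/C=C\C[C@]1(O)C=C(Cl)C(=O)[C@H]1[C@H](O)[C@@H]2O[C@H]2CCCC(=O)OC | intermediate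
17 | methyl 4-[(2S,3R)-3-{(S)-acetoxy[(1S,5R)-3-chloro-5-hydroxy-5-[(2Z)-oct-2-en-1-yl]-2-oxocyclopent-3-en-1-yl]methyl}oxiran-2-yl]butanoate | CCCCC/C=C\C[C@]1(O)C=C(Cl)C(=O)[C@H]1[C@H](OC(C)=O)[C@@H]2O[C@H]2CCCC(=O)OC | intermediate
18 | methyl (5S)-5-[(2S,3S,3aS,6aR)-3-acetoxy-5-chloro-6a-[(2Z)-oct-2-en-1-yl]-4-oxo-3,3a,4,6a-tetrahydro-2H-cyclopenta[b]furan-2-yl]-5-hydroxypentanoate | CCCCC/C=C\C[C@]12C=C(Cl)C(=O)[C@H]1[C@H](OC(C)=O)[C@H]([C@H](CCCC(=O)OC)O)O2 | intermediate
19 | methyl (5R)-5-acetoxy-5-[(2S,3S,3aS,6aR)-3-acetoxy-5-chloro-6a-[(2Z)-oct-2-en-1-yl]-4-oxo-3,3a,4,6a-tetrahydro-2H-cyclopenta[b]furan-2-yl]pentanoate | CCCCC/C=C\C[C@]12C=C(Cl)C(=O)[C@H]1[C@H](OC(C)=O)[C@H]([C@@H](CCCC(=O)OC)OC(C)=O)O2 | target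

**Step count and risks**
Total steps: 9. Longest linear sequence: 7 (steps 1, 2, 3, 6, 7, 8, 9); steps 4 and 5 form the side branch.

Three steps most likely to fail:

Step 1 (the new reaction): the ee may be low on this compact ring, and a second allylation of the product is possible. The fallback sets out from 1 and comes back at 4. Compound 1 is stirred with 2 in toluene at room temperature without the diol (uncatalysed closed-transition-state allylboration) to give racemic diisopropyl 4-oxo-1-(prop-2-en-1-yl)cyclopent-2-en-1-yl borate F1 (not isolated). Aqueous work-up gives racemic 4-hydroxy-4-(prop-2-en-1-yl)cyclopent-2-en-1-one F2. Preparative chiral SFC on an amylose carbamate phase delivers 4 and sets aside (4S)-4-hydroxy-4-(prop-2-en-1-yl)cyclopent-2-en-1-one F3. Enantiopurity then comes from resolution instead of catalysis.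

Step 6: the dianion may give poor C7/C8 control, retro-aldol opening at C12, or Payne rearrangement of the aldolate. The fallback sets out from 9 and comes back at 17. TMSCl and imidazole in DMF give (4R)-2-chloro-4-[(2Z)-oct-2-en-1-yl]-4-(trimethylsilyloxy)cyclopent-2-en-1-one F4. LDA (1.1 equiv) in THF at −78 °C gives its lithium enolate F5 (not isolated). Addition of 13 gives the lithium aldolate F6 (not isolated), which is acetylated in the flask with Ac2O to the 7-O-acetyl-12-O-trimethylsilyl aldol F7. PPTS in MeOH at 0 °C removes the silyl group to give 17. This is the protected mono-enolate aldol long used for this ring type, and it also removes the separate acetylation step.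

Step 9: the C5 alcohol is hindered and next to the ring oxygen, so the Mitsunobu reaction may stall or eliminate, and 1,3-acetyl migration from O7 is possible. The fallback sets out from 18 and comes back at 19. Chloromethanesulfonyl chloride and pyridine in CH2Cl2 at 0 °C give methyl (5S)-5-[(2R,3S,3aS,6aR)-3-acetoxy-5-chloro-6a-[(2Z)-oct-2-en-1-yl]-4-oxo-3,3a,4,6a-tetrahydro-2H-cyclopenta[b]furan-2-yl]-5-[(chloromethanesulfonyl)oxy]pentanoate F8. CsOAc with 18-crown-6 in toluene at 50 °C displaces the sulfonate with inversion to give 19.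

**Further compounds**
F1 | step 1 | racemic diisopropyl 4-oxo-1-(prop-2-en-1-yl)cyclopent-2-en-1-yl borate | C=CCC1(OB(OC(C)C)OC(C)C)C=CC(=O)C1
F2 | step 1 | racemic 4-hydroxy-4-(prop-2-en-1-yl)cyclopent-2-en-1-one | C=CCC1(O)C=CC(=O)C1
F3 | step 1 | (4S)-4-hydroxy-4-(prop-2-en-1-yl)cyclopent-2-en-1-one | C=CC[C@@]1(O)C=CC(=O)C1
F4 | step 6 | (4R)-2-chloro-4-[(2Z)-oct-2-en-1-yl]-4-(trimethylsilyloxy)cyclopent-2-en-1-one | CCCCC/C=C\C[C@]1(O[Si](C)(C)C)C=C(Cl)C(=O)C1
F5 | step 6 | lithium (3R)-5-chloro-3-[(2Z)-oct-2-en-1-yl]-3-(trimethylsilyloxy)cyclopenta-1,4-dien-1-olate | CCCCC/C=C\C[C@]1(O[Si](C)(C)C)C=C(Cl)C([O-])=C1.[Li+]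
F6 | step 6 | lithium O7-aldolate of the 12-O-trimethylsilyl aldol (5S,6S,7S,8S,12R) | CCCCC/C=C\C[C@]1(O[Si](C)(C)C)C=C(Cl)C(=O)[C@H]1[C@H]([O-])[C@@H]2O[C@H]2CCCC(=O)OC.[Li+]
F7 | step 6 | 12-O-trimethylsilyl ether of 17 (5S,6R,7S,8S,12R) | CCCCC/C=C\C[C@]1(O[Si](C)(C)C)C=C(Cl)C(=O)[C@H]1[C@H](OC(C)=O)[C@@H]2O[C@H]2CCCC(=O)OC
F8 | step 9 | 5-O-chloromethanesulfonate of 18 (5S) | CCCCC/C=C\C[C@]12C=C(Cl)C(=O)[C@H]1[C@H](OC(C)=O)[C@H]([C@H](CCCC(=O)OC)OS(=O)(=O)CCl)O2
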